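**Plan**
- Retrosynthetic cuts: the pyranone of unit 1 (the 5,7-dihydroxyflavone) at O1–C2 and C2–C3; then ring B of unit 1 at C5'–C6' and C1'–C2' ([4+2] with methyl propiolate); then the diene back to an allyl group on C8''; then C8''–allyl back to O7''–allyl (Claisen); last the pyranone of unit 2 (the 7''-methoxyflavone) at O1''–C2'' and C2''–C3''.
- Forward ring order: pyranone of unit 2 on a phloroglucinol ring A; ring B of unit 1 by cycloaddition and DDQ dehydrogenation; pyranone of unit 1 on a second phloroglucinol ring; all benzyl ethers removed at the end.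
- Enabling feature: in ring A of unit 2, O7'' is the neighbour of C8''. A [3,3] shift moves an allyl group from O7'' to C8'', frees O7'' for the methyl group and places C3', C4' and C5' of ring B on C8''. Wacker oxidation, methylenation (C2') and silylation turn the allyl group into a 2-silyloxydiene whose oxygen on C4' steers the ester carbon to C1'.
- Stereochemistry: the target has no stereocentre; only regiochemistry is controlled (Claisen shift to C8'', para orientation in the cycloaddition).

Key step: step 9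

Remark: the C3'–C8'' axis carries only three ortho substituents and is treated as freely rotating; 4-(benzyloxy)benzoyl chloride is taken as purchasable.
Abbreviation: Fl = 5-(benzyloxy)-2-[4-(benzyloxy)phenyl]-7-methoxy-4-oxo-4H-chromen-8-yl (unit 2 bonded through C8'').

**Step 1**
Reactants: 1 2',4',6'-trihydroxyacetophenone; 2 4-(benzyloxy)benzoyl chloride
Product: 4 2-[4-(benzyloxy)phenyl]-5,7-dihydroxy-4H-chromen-4-one (4'-O-benzylapigenin), via beta-diketone 3 (not isolated)
Conditions: LiN(SiMe3)2 (5 equiv), THF, −78 °C to rt; aq. HCl; crude in AcOH, H2SO4 (cat.), 95 °C, 1 h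
Reagents that add atoms: none
Why: Claisen-type C-acylation of the lithium polyanion of the polyhydroxyacetophenone (the enolate carbon is its most nucleophilic site, so no O-protection is needed) gives the 1,3-diketone, and acid-catalysed cyclodehydration then closes the pyranone of unit 2 under conditions short and dilute enough to keep the aryl benzyl ether.

**Step 2**
Reactants: 4 4'-O-benzylapigenin; 5 allyl bromide
Product: 6 7-(allyloxy)-2-[4-(benzyloxy)phenyl]-5-hydroxy-4H-chromen-4-one
Conditions: 5 (1.1 equiv), K2CO3 (1.2 equiv), acetone, reflux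
Reagents that add atoms: none
Why: Williamson ether synthesis that is selective for O7 because the 5-OH is locked in a hydrogen bond to the C4 carbonyl and is much less acidic and nucleophilic.

**Step 3**
Reactants: 6 7-O-allyl flavone
Product: 7 7-(allyloxy)-5-(benzyloxy)-2-[4-(benzyloxy)phenyl]-4H-chromen-4-one
Conditions: BnBr (1.5 equiv), K2CO3, Bu4NI (cat.), DMF, 70 °C
Reagents that add atoms: benzyl bromide, BrCc1ccccc1
Why: Williamson ether synthesis on the chelated 5-OH, which needs a polar aprotic solvent and heat but is routine for 5-hydroxyflavones and leaves the allyl ether alone.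

**Step 4**
Reactants: 7 7-O-allyl-5-O-benzyl flavone
Product: 8 8-allyl-5-(benzyloxy)-2-[4-(benzyloxy)phenyl]-7-hydroxy-4H-chromen-4-one
Conditions: PhNEt2, 200 °C, sealed tube
Reagents that add atoms: none
Why: Aromatic Claisen rearrangement ([3,3] shift then tautomerization), expected at C8 because the C7–C8 bond of a benzopyran-4-one has the higher double-bond character and C6 is shielded by the 5-benzyloxy group; it also frees the 7-OH for methylation.

**Step 5**
Reactants: 8 8-allyl-7-hydroxy flavone
Product: 9 8-allyl-5-(benzyloxy)-2-[4-(benzyloxy)phenyl]-7-methoxy-4H-chromen-4-one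
Conditions: MeI, K2CO3, acetone, reflux
Reagents that add atoms: methyl iodide, CI
Why: Williamson methylation of the only free phenol installs the 7''-methoxy group of the target.

**Step 6**
Reactants: 9 8-allyl-7-methoxy flavone
Product: 10 5-(benzyloxy)-2-[4-(benzyloxy)phenyl]-7-methoxy-8-(2-oxopropyl)-4H-chromen-4-one
Conditions: PdCl2 (10 mol %), CuCl (20 mol %), O2 (1 atm), DMF/H2O (7:1), rt
Reagents that add atoms: water, O
Why: Tsuji-Wacker oxidation, in which Markovnikov hydroxypalladation of the terminal alkene by water and beta-hydride elimination give the methyl ketone while CuCl and O2 return zerovalent palladium to divalent palladium; the electron-poor C2–C3 bond of the pyranone and the benzyl ethers are inert.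

**Step 7**
Reactants: 10 aryl acetone
Product: 11 5-(benzyloxy)-2-[4-(benzyloxy)phenyl]-7-methoxy-8-(3-oxobut-1-en-2-yl)-4H-chromen-4-one
Conditions: (CH2O)n (3 equiv), i-Pr2NH2+ CF3CO2− (1 equiv), CF3CO2H (10 mol %), THF, 65 °C
Reagents that add atoms: paraformaldehyde (reacts as formaldehyde), C=O
Why: Mannich reaction through the secondary ammonium salt followed by beta-elimination of the amine (direct alpha-methylenation of a ketone), which takes place at the benzylic CH2 as the more acidic and more substituted alpha-position, as in the known conversion of arylacetones into 3-arylbut-3-en-2-ones.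

**Step 8**
Reactants: 11 alpha-aryl enone
Product: 12 5-(benzyloxy)-2-[4-(benzyloxy)phenyl]-8-{3-[(tert-butyldimethylsilyl)oxy]buta-1,3-dien-2-yl}-7-methoxy-4H-chromen-4-one
Conditions: TBSOTf (1.3 equiv), Et3N (2 equiv), CH2Cl2, 0 °C; filtration through Et3N-washed silica, used at once
Reagents that add atoms: tert-butyldimethylsilyl trifluoromethanesulfonate, CC(C)(C)[Si](C)(C)OS(=O)(=O)C(F)(F)F
Why: Silyl enol ether formation by soft enolization, which can only give one 2-silyloxy-1,3-diene because the methyl group is the sole enolizable position left, the bulky silyl group making the diene robust enough to handle.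

**Step 9**
Reactants: 12 8-(3-silyloxybuta-1,3-dien-2-yl)flavone; 13 methyl propiolate
Product: 14 methyl 4-[(tert-butyldimethylsilyl)oxy]-5-Fl-cyclohexa-1,4-diene-1-carboxylate (Fl on the sp2 carbon next to the silyloxy carbon)
Conditions: 13 (5 equiv), BHT (cat.), toluene, 110 °C, sealed tube
Reagents that add atoms: none
Why: The step is a thermal, concerted but asynchronous [4+2] cycloaddition between the HOMO of the 2-silyloxydiene and the LUMO of the propiolate, in which the enol ether CH2 (C5') bonds ahead to the ester-remote alkyne carbon (C6') and the second CH2 (C2') closes onto the ester-bearing carbon (C1'). The closest known reaction type is the Diels-Alder reaction of 2-(trialkylsilyloxy)buta-1,3-dienes with propiolate esters, which gives cyclohexa-1,4-dienes that are dehydrogenated to 4-oxygenated benzoates. Ring B of unit 1 is closed by intermolecular cycloaddition, both sigma bonds being formed suprafacially on the s-cis diene, to give a six-membered carbocycle at the cyclohexa-1,4-diene oxidation level. No stereocentre is created, so nothing beyond orientation has to be controlled. The step needs the para orientation (ester carbon 1,4 to the silyloxy carbon, hence 1,3 to the flavonyl carbon), and the silyloxy group secures it as the only strong donor on the diene, since the di-ortho-substituted flavon-8-yl group is twisted out of the diene plane and cannot exert the opposing conjugative bias of a planar 2-aryl group. The 2,3-disubstitution keeps the s-cis conformer accessible and the C8''–C3' bond is already present as an unhindered bond to an sp2 carbon, so the crowded biaryl only emerges in the following dehydrogenation.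

**Step 10**
Reactants: 14 cyclohexa-1,4-diene ester
Product: 15 methyl 4-[(tert-butyldimethylsilyl)oxy]-3-Fl-benzoate
Conditions: DDQ (1.1 equiv), toluene, rt
Reagents that add atoms: none
Why: DDQ dehydrogenation, in which hydride abstraction from a doubly allylic CH2 and proton loss give the arene, the gain in aromaticity making it fast at room temperature so that the silyl ether and the benzyl ethers are kept.

**Step 11**
Reactants: 15 aryl silyl ether
Product: 16 methyl 4-(benzyloxy)-3-Fl-benzoate
Conditions: CsF (2 equiv), BnBr (1.5 equiv), DMF, rt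
Reagents that add atoms: benzyl bromide, BrCc1ccccc1
Why: Fluoride desilylation to the phenoxide and Williamson benzylation in the same pot, needed because an aryl silyl ether would not survive the saponification and a free phenol would compete in the later esterification.

**Step 12**
Reactants: 16 methyl benzoate
Product: 17 4-(benzyloxy)-3-Fl-benzoic acid
Conditions: LiOH, THF/MeOH/H2O, 40 °C; then aq. HCl
Reagents that add atoms: lithium hydroxide, [Li+].[OH-]
Why: Saponification of the methyl ester under conditions mild enough for the pyranone (any ring-opened diketone would reclose on acidification), with benzyl and methyl ethers inert.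

**Step 13**
Reactants: 1 2',4',6'-trihydroxyacetophenone
Product: 18 1-[2,4-bis(benzyloxy)-6-hydroxyphenyl]ethan-1-one
Conditions: BnBr (2.1 equiv), K2CO3, DMF, rt to 60 °C
Reagents that add atoms: benzyl bromide, BrCc1ccccc1
Why: Williamson ether synthesis that stops at the dibenzyl ether because the last ortho-OH is strongly hydrogen-bonded to the acetyl group.

**Step 14**
Reactants: 17 biaryl acid; 18 2-hydroxy-4,6-bis(benzyloxy)acetophenone
Product: 19 2-acetyl-3,5-bis(benzyloxy)phenyl 4-(benzyloxy)-3-Fl-benzoate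
Conditions: DCC, DMAP (cat.), CH2Cl2, rt
Reagents that add atoms: none
Why: Steglich esterification, in which the O-acylisourea from DCC is relayed by DMAP to the hindered, hydrogen-bonded phenol, the usual way to the aryl esters used for Baker-Venkataraman rearrangement.

**Step 15**
Reactants: 19 aryl ester
Product: 21 5,7-bis(benzyloxy)-2-[4-(benzyloxy)-3-Fl-phenyl]-4H-chromen-4-one, via Baker-Venkataraman diketone 20 (not isolated)
Conditions: LiN(SiMe3)2 (3 equiv), THF, −20 °C to rt; AcOH quench, THF removed; NaOAc, AcOH, 100 °C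
Reagents that add atoms: none
Why: Baker-Venkataraman rearrangement (the methyl ketone enolate takes the neighbouring aroyl group in an intramolecular Claisen-type acyl transfer driven by formation of the diketone enolate) followed by cyclodehydration of the o-hydroxyaryl 1,3-diketone in buffered acetic acid, which closes the pyranone of unit 1 without attacking benzyl ethers.

**Step 16**
Reactants: 21 penta-O-benzyl derivative of the target
Product: 22 target
Conditions: H2 (1 atm), Pd/C (10 wt %), THF/MeOH, rt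
Reagents that add atoms: none
Why: Catalytic hydrogenolysis should cleave the five benzyl ethers while the aryl methyl ether and, at one atmosphere and room temperature, the C2–C3 double bonds of both pyranones remain.

**Compound list**
1 | 2',4',6'-trihydroxyacetophenone | CC(=O)c1c(O)cc(O)cc1O | starting material
2 | 4-(benzyloxy)benzoyl chloride | O=C(Cl)c1ccc(OCc2ccccc2)cc1 | starting material
3 | 1-[4-(benzyloxy)phenyl]-3-(2,4,6-trihydroxyphenyl)propane-1,3-dione | O=C(CC(=O)c1c(O)cc(O)cc1O)c1ccc(OCc2ccccc2)cc1 | intermediate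
4 | 2-[4-(benzyloxy)phenyl]-5,7-dihydroxy-4H-chromen-4-one | O=c1cc(-c2ccc(OCc3ccccc3)cc2)oc2cc(O)cc(O)c12 | intermediate
5 | allyl bromide | C=CCBr | starting material
6 | 7-(allyloxy)-2-[4-(benzyloxy)phenyl]-5-hydroxy-4H-chromen-4-one | C=CCOc1cc(O)c2c(=O)cc(-c3ccc(OCc4ccccc4)cc3)oc2c1 | intermediate
7 | 7-(allyloxy)-5-(benzyloxy)-2-[4-(benzyloxy)phenyl]-4H-chromen-4-one | C=CCOc1cc(OCc2ccccc2)c2c(=O)cc(-c3ccc(OCc4ccccc4)cc3)oc2c1 | intermediate
8 | 8-allyl-5-(benzyloxy)-2-[4-(benzyloxy)phenyl]-7-hydroxy-4H-chromen-4-one | C=CCc1c(O)cc(OCc2ccccc2)c2c(=O)cc(-c3ccc(OCc4ccccc4)cc3)oc12 | intermediate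
9 | 8-allyl-5-(benzyloxy)-2-[4-(benzyloxy)phenyl]-7-methoxy-4H-chromen-4-one | C=CCc1c(OC)cc(OCc2ccccc2)c2c(=O)cc(-c3ccc(OCc4ccccc4)cc3)oc12 | intermediate
10 | 5-(benzyloxy)-2-[4-(benzyloxy)phenyl]-7-methoxy-8-(2-oxopropyl)-4H-chromen-4-one | CC(=O)Cc1c(OC)cc(OCc2ccccc2)c2c(=O)cc(-c3ccc(OCc4ccccc4)cc3)oc12 | intermediate
11 | 5-(benzyloxy)-2-[4-(benzyloxy)phenyl]-7-methoxy-8-(3-oxobut-1-en-2-yl)-4H-chromen-4-one | CC(=O)C(=C)c1c(OC)cc(OCc2ccccc2)c2c(=O)cc(-c3ccc(OCc4ccccc4)cc3)oc12 | intermediate
12 | 5-(benzyloxy)-2-[4-(benzyloxy)phenyl]-8-{3-[(tert-butyldimethylsilyl)oxy]buta-1,3-dien-2-yl}-7-methoxy-4H-chromen-4-one | C=C(O[Si](C)(C)C(C)(C)C)C(=C)c1c(OC)cc(OCc2ccccc2)c2c(=O)cc(-c3ccc(OCc4ccccc4)cc3)oc12 | intermediate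
13 | methyl propiolate | C#CC(=O)OC | starting material
14 | methyl 5-{5-(benzyloxy)-2-[4-(benzyloxy)phenyl]-7-methoxy-4-oxo-4H-chromen-8-yl}-4-[(tert-butyldimethylsilyl)oxy]cyclohexa-1,4-diene-1-carboxylate | COC(=O)C1=CCC(O[Si](C)(C)C(C)(C)C)=C(C1)c1c(OC)cc(OCc2ccccc2)c2c(=O)cc(-c3ccc(OCc4ccccc4)cc3)oc12 | intermediate
15 | methyl 3-{5-(benzyloxy)-2-[4-(benzyloxy)phenyl]-7-methoxy-4-oxo-4H-chromen-8-yl}-4-[(tert-butyldimethylsilyl)oxy]benzoate | COC(=O)c1ccc(O[Si](C)(C)C(C)(C)C)c(c1)-c1c(OC)cc(OCc2ccccc2)c2c(=O)cc(-c3ccc(OCc4ccccc4)cc3)oc12 | intermediate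
16 | methyl 4-(benzyloxy)-3-{5-(benzyloxy)-2-[4-(benzyloxy)phenyl]-7-methoxy-4-oxo-4H-chromen-8-yl}benzoate | COC(=O)c1ccc(OCc2ccccc2)c(c1)-c1c(OC)cc(OCc2ccccc2)c2c(=O)cc(-c3ccc(OCc4ccccc4)cc3)oc12 | intermediate
17 | 4-(benzyloxy)-3-{5-(benzyloxy)-2-[4-(benzyloxy)phenyl]-7-methoxy-4-oxo-4H-chromen-8-yl}benzoic acid | OC(=O)c1ccc(OCc2ccccc2)c(c1)-c1c(OC)cc(OCc2ccccc2)c2c(=O)cc(-c3ccc(OCc4ccccc4)cc3)oc12 | intermediate
18 | 1-[2,4-bis(benzyloxy)-6-hydroxyphenyl]ethan-1-one | CC(=O)c1c(O)cc(OCc2ccccc2)cc1OCc1ccccc1 | intermediate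
19 | 2-acetyl-3,5-bis(benzyloxy)phenyl 4-(benzyloxy)-3-{5-(benzyloxy)-2-[4-(benzyloxy)phenyl]-7-methoxy-4-oxo-4H-chromen-8-yl}benzoate | CC(=O)c1c(OCc2ccccc2)cc(OCc2ccccc2)cc1OC(=O)c1ccc(OCc2ccccc2)c(c1)-c1c(OC)cc(OCc2ccccc2)c2c(=O)cc(-c3ccc(OCc4ccccc4)cc3)oc12 | intermediate
20 | 1-[2,4-bis(benzyloxy)-6-hydroxyphenyl]-3-[4-(benzyloxy)-3-{5-(benzyloxy)-2-[4-(benzyloxy)phenyl]-7-methoxy-4-oxo-4H-chromen-8-yl}phenyl]propane-1,3-dione | O=C(CC(=O)c1ccc(OCc2ccccc2)c(c1)-c1c(OC)cc(OCc2ccccc2)c2c(=O)cc(-c3ccc(OCc4ccccc4)cc3)oc12)c1c(O)cc(OCc2ccccc2)cc1OCc1ccccc1 | intermediate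
21 | 5,7-bis(benzyloxy)-2-[4-(benzyloxy)-3-{5-(benzyloxy)-2-[4-(benzyloxy)phenyl]-7-methoxy-4-oxo-4H-chromen-8-yl}phenyl]-4H-chromen-4-one | COc1cc(OCc2ccccc2)c2c(=O)cc(-c3ccc(OCc4ccccc4)cc3)oc2c1-c1cc(-c2cc(=O)c3c(OCc4ccccc4)cc(OCc4ccccc4)cc3o2)ccc1OCc1ccccc1 | intermediate
22 | target | COc1cc(O)c2c(=O)cc(-c3ccc(O)cc3)oc2c1-c1cc(-c2cc(=O)c3c(O)cc(O)cc3o2)ccc1O | target

**Step count**
Total: 16 steps. Longest linear sequence: 15 steps (steps 1 to 12 and 14 to 16); step 13 is a one-step side branch.

**Steps most likely to fail**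

Step 9 (cycloaddition). The hindered diene may desilylate or polymerize faster than it adds the alkyne, or the orientation may erode if the aryl group opposes the silyloxy donor. The fallback forms the C3'–C8'' bond by cross-coupling instead of building ring B; it sets out from 4 and returns at 16, so steps 2 to 11 are not needed. Methylation of O7 of 4 (MeI, K2CO3, acetone) gives 2-[4-(benzyloxy)phenyl]-5-hydroxy-7-methoxy-4H-chromen-4-one F1. Benzylation (BnBr, K2CO3, DMF, 70 °C) gives 5-(benzyloxy)-2-[4-(benzyloxy)phenyl]-7-methoxy-4H-chromen-4-one F2. Iodination with I2 and CF3CO2Ag in CH2Cl2, expected at C8 for a 5,7-dialkoxyflavone, gives 5-(benzyloxy)-2-[4-(benzyloxy)phenyl]-8-iodo-7-methoxy-4H-chromen-4-one F3. The partner comes from purchased methyl 3-bromo-4-hydroxybenzoate: benzylation gives methyl 4-(benzyloxy)-3-bromobenzoate F4, and Miyaura borylation (bis(pinacolato)diboron, Pd(dppf)Cl2, KOAc, dioxane, 90 °C) gives methyl 4-(benzyloxy)-3-(4,4,5,5-tetramethyl-1,3,2-dioxaborolan-2-yl)benzoate F5. Suzuki-Miyaura coupling of F3 with F5 (Pd(OAc)2, SPhos, K3PO4, toluene/water, 100 °C) should then give 16.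

Step 7 (methylenation). Aminomethylation may occur at the methyl group instead of the crowded benzylic carbon, or go on to bis-alkylation. The fallback moves the methylenation to an aldehyde that has a single alpha-position; it sets out from 9 and returns at 11. Lemieux-Johnson cleavage of the allyl group (OsO4 cat., NaIO4, 2,6-lutidine, dioxane/water) gives 2-Fl-acetaldehyde F6. Amine-catalysed alpha-methylenation (aq. CH2O, pyrrolidine and propionic acid cat., i-PrOH, 45 °C) gives 2-Fl-prop-2-enal F7. Aldehyde-selective methyl addition with MeTi(Oi-Pr)3 (THF, −40 °C), which spares the pyranone carbonyl, gives 5-(benzyloxy)-2-[4-(benzyloxy)phenyl]-8-(3-hydroxybut-1-en-2-yl)-7-methoxy-4H-chromen-4-one F8 (racemic). Oxidation with Dess-Martin periodinane gives 11.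

Step 6 (Wacker oxidation). A palladium hydride may shift the double bond into conjugation with ring A, or oxidation may turn to the terminal carbon under the influence of the flanking ether oxygens. The fallback hydrates the alkene by hydrogen-atom transfer, which has no such isomerization path; it sets out from 9 and returns at 10. Mukaiyama hydration (Co(acac)2 cat., PhSiH3, O2, i-PrOH/THF, rt) gives 5-(benzyloxy)-2-[4-(benzyloxy)phenyl]-8-(2-hydroxypropyl)-7-methoxy-4H-chromen-4-one F9 (racemic). Oxidation with Dess-Martin periodinane gives 10.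

**Further compounds**
F1 | step 9 | 2-[4-(benzyloxy)phenyl]-5-hydroxy-7-methoxy-4H-chromen-4-one | COc1cc(O)c2c(=O)cc(-c3ccc(OCc4ccccc4)cc3)oc2c1
F2 | step 9 | 5-(benzyloxy)-2-[4-(benzyloxy)phenyl]-7-methoxy-4H-chromen-4-one | COc1cc(OCc2ccccc2)c2c(=O)cc(-c3ccc(OCc4ccccc4)cc3)oc2c1
F3 | step 9 | 5-(benzyloxy)-2-[4-(benzyloxy)phenyl]-8-iodo-7-methoxy-4H-chromen-4-one | COc1cc(OCc2ccccc2)c2c(=O)cc(-c3ccc(OCc4ccccc4)cc3)oc2c1I
F4 | step 9 | methyl 4-(benzyloxy)-3-bromobenzoate | COC(=O)c1ccc(OCc2ccccc2)c(Br)c1
F5 | step 9 | methyl 4-(benzyloxy)-3-(4,4,5,5-tetramethyl-1,3,2-dioxaborolan-2-yl)benzoate | COC(=O)c1ccc(OCc2ccccc2)c(c1)B1OC(C)(C)C(C)(C)O1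
F6 | step 7 | 2-{5-(benzyloxy)-2-[4-(benzyloxy)phenyl]-7-methoxy-4-oxo-4H-chromen-8-yl}acetaldehyde | O=CCc1c(OC)cc(OCc2ccccc2)c2c(=O)cc(-c3ccc(OCc4ccccc4)cc3)oc12
F7 | step 7 | 2-{5-(benzyloxy)-2-[4-(benzyloxy)phenyl]-7-methoxy-4-oxo-4H-chromen-8-yl}prop-2-enal | C=C(C=O)c1c(OC)cc(OCc2ccccc2)c2c(=O)cc(-c3ccc(OCc4ccccc4)cc3)oc12
F8 | step 7 | 5-(benzyloxy)-2-[4-(benzyloxy)phenyl]-8-(3-hydroxybut-1-en-2-yl)-7-methoxy-4H-chromen-4-one (racemic) | CC(O)C(=C)c1c(OC)cc(OCc2ccccc2)c2c(=O)cc(-c3ccc(OCc4ccccc4)cc3)oc12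
F9 | step 6 | 5-(benzyloxy)-2-[4-(benzyloxy)phenyl]-8-(2-hydroxypropyl)-7-methoxy-4H-chromen-4-one (racemic) | CC(O)Cc1c(OC)cc(OCc2ccccc2)c2c(=O)cc(-c3ccc(OCc4ccccc4)cc3)oc12
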